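**Retrosynthetic overview**
1. Feature: the cyclohexanol ring C1–C6, with its C1 methyl and with C8 of the isopropenyl group on C4, is an intact head-to-tail C10 chain. Cutting only ring bond C3–C4 unfolds it to the geraniol skeleton (ring C1/C2 = geraniol C3/C2, ring C3 = geraniol C1, C4=C8 = the 6,7-alkene).
2. Last disconnections: the gem-diprenyl carbon of the dearomatised triketone ring goes back to an aromatic acylphloroglucinol plus two prenyl bromide. The isobutyryl group goes back to ortho-lithiation of the MOM-protected arene.
3. Key disconnection: C3–C4 goes back to an open-chain primary iodide. A 6-exo radical closure with cobalt-mediated loss of hydrogen makes the ring, C4 and the isopropenyl group in one operation.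
4. C1 and C2 are set in the open chain by asymmetric epoxidation of geraniol and backside opening at C2 with a phloroglucinol-derived aryl-copper reagent. This gives the hydroxyl-cis-to-aryl relationship.
5. Ring order: the phloroglucinol carbocycle is bought, the cyclohexane is the only ring formed (step 5), and the arene is dearomatised last (step 8).

Key step: step 5

Assumption: the triketone ring of the target is treated as the drawn enol tautomer of a rapidly equilibrating set, and the tertiary hydroxyl is taken to be silylated along with the phenols under the excess TMSOTf of step 7 (harmless, since the methanolysis frees all four oxygens).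

Step 1
Reactants: 1 geraniol
Product: 2 [(2R,3R)-3-methyl-3-(4-methylpent-3-en-1-yl)oxiran-2-yl]methanol ((2R,3R)-2,3-epoxygeraniol)
Conditions: Ti(Oi-Pr)4 (5 mol %), D-(−)-diethyl tartrate (7 mol %), t-BuOOH (anhydrous, decane), 4 Å MS, CH2Cl2, −20 °C
Reagents that add atoms: tert-butyl hydroperoxide CC(C)(C)OO
Why: Sharpless asymmetric epoxidation: titanium binds the allylic hydroxyl, so only the 2,3-alkene and not the remote 6,7-alkene is oxidised, and the D-(−)-tartrate ligand directs oxygen to the face that gives the (2R,3R)-epoxide, which fixes the carbinol centre (target C1) and prepares C2 for one inversion.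

Step 2
Reactants: 3 phloroglucinol
Product: 4 1,3,5-tris(methoxymethoxy)benzene
Conditions: NaH, MOMCl, DMF, 0 °C → rt
Reagents that add atoms: chloromethyl methyl ether COCCl
Why: Williamson-type O-alkylation of the three phenoxides with a hard, reactive chloromethyl ether gives the tris-acetal, whose OMOM groups survive the organometallic, radical and basic steps and direct both later metalations.

Step 3
Reactants: 4 1,3,5-tris(methoxymethoxy)benzene; 2 (2R,3R)-2,3-epoxygeraniol
Product: 7 (2S,3R)-3,7-dimethyl-2-[2,4,6-tris(methoxymethoxy)phenyl]oct-6-ene-1,3-diol, via aryllithium 5 (not isolated), via arylmagnesium bromide 6 (not isolated)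
Conditions: 4 (3 equiv), n-BuLi, THF, 0 °C; MgBr2·OEt2, 0 °C; CuI (10 mol % on Mg), −30 °C; then 2, −30 → 0 °C; sat. aq NH4Cl
Reagents that add atoms: none
Why: Directed ortho-metalation between two OMOM groups, Li-to-Mg exchange and copper-catalysed SN2 opening of a 2,3-epoxy alcohol: C3 is fully substituted, so sp2 Grignard/CuI reagents attack this substrate class at C2 to give 1,3-diols, the covalent magnesium alkoxide holds back Payne migration of the epoxide, and backside attack inverts C2, which places aryl and hydroxyl on the same face of the later ring (2S,3R).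

Step 4
Reactants: 7 (2S,3R)-diol
Product: 8 (2R,3R)-1-iodo-3,7-dimethyl-2-[2,4,6-tris(methoxymethoxy)phenyl]oct-6-en-3-ol
Conditions: PPh3 (slight excess), imidazole, I2 (premixed), CH2Cl2, 0 °C, dark; used promptly
Reagents that add atoms: iodine II
Why: Appel-type iodination (PPh3/I2/imidazole): only the primary hydroxyl gives an alkoxyphosphonium ion that iodide can displace, the tertiary alcohol does not react, premixing leaves no free iodine for iodoetherification of the alkene or iodination of the arene, imidazole keeps the MOM groups safe, and no stereocentre is touched (C2 turns from S to R only through the CIP rank of CH2I).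

Step 5
Reactants: 8 (2R,3R)-iodide
Product: 9 (1R,2R,4S)-1-methyl-4-(prop-1-en-2-yl)-2-[2,4,6-tris(methoxymethoxy)phenyl]cyclohexan-1-ol
Conditions: Ph3Sn–Co(dmgH)2(py) (10–15 mol %), i-Pr2NEt (2 equiv), degassed MeCN (0.01 M), blue LED, 25 °C
Reagents that add atoms: none
Why: Blue light breaks the Sn–Co bond of the precatalyst, iodine is abstracted from 8 (in later turnovers by Co(I), via a photolabile alkyl–Co(III)), the primary C3 radical adds to C4 of the C4=C8 alkene, and the tertiary C8 radical hands a methyl hydrogen to Co(II), after which i-Pr2NEt deprotonates H–Co(III) back to Co(I). This is the cobaloxime-catalysed intramolecular Heck-type coupling of unactivated alkyl iodides with alkenes (radical cyclisation followed by dehydrocobaltation), a reaction type established for 5-exo and 6-exo closures and for turning prenyl acceptors into isopropenyl groups. The cyclohexane ring closes 6-exo-trig through the new C3–C4 bond. C4 is controlled by the two existing centres through a chair-like transition state with the C2 aryl group and the C1 methyl equatorial and the C1 hydroxyl axial, in which the C4=C8 unit lies pseudo-equatorial to keep C8 and its Z-methyl away from the axial hydrogens at C2 and C6, so that C8 ends cis to the aryl group (4S). The radical must cyclise before it is lost by β-hydrogen transfer to cobalt, 1,5-hydrogen shift from the allylic C5–H or 1,2-aryl shift: its only β-hydrogen (C2–H) is buried between two ortho OMOM groups and the fully substituted C1, capture by Co(II) is reversible under light, the C1/C2 substituents compress the chain towards closure, and low cobalt loading and high dilution are used. Hydrogen must leave from a C8 methyl and not from C4–H, which the flat, bulky cobaloxime secures by preferring six exposed methyl hydrogens over one hindered ring methine, while the amine removes H–Co(III) before it can re-add and isomerise the 1,1-disubstituted alkene.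

Step 6
Reactants: 9 cyclohexanol; 10 N-methoxy-N-methylisobutyramide
Product: 12 1-{3-[(1R,2R,5S)-2-hydroxy-2-methyl-5-(prop-1-en-2-yl)cyclohexyl]-2,4,6-tris(methoxymethoxy)phenyl}-2-methylpropan-1-one, via dilithiated alkoxide-aryllithium 11 (not isolated)
Conditions: n-BuLi (2.3 equiv), THF, 0 °C; then 10, −78 → 0 °C; sat. aq NH4Cl
Reagents that add atoms: none
Why: Directed ortho-metalation and Weinreb ketone synthesis: the first equivalent of n-BuLi masks the tertiary alcohol as its alkoxide, the second removes one of the two interchangeable ring hydrogens that each lie between two OMOM groups, and the Weinreb amide acylates the aryl carbanion once without esterifying the hindered alkoxide, so that no stereocentre or alkene is affected.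

Step 7
Reactants: 12 tris-MOM aryl ketone
Product: 14 1-{2,4,6-trihydroxy-3-[(1R,2R,5S)-2-hydroxy-2-methyl-5-(prop-1-en-2-yl)cyclohexyl]phenyl}-2-methylpropan-1-one, via tetrakis(trimethylsilyl) ether 13 (not isolated)
Conditions: TMSOTf (8 equiv), 2,2′-bipyridyl (12 equiv), MeCN, 0 °C → rt; hexane/cold water partition; citric acid (cat.), MeOH, rt, Ar
Reagents that add atoms: none
Why: Silyl triflate/2,2′-bipyridyl cleavage of aromatic MOM ethers (acetal-to-silyl-ether exchange) followed by methanolysis: no free strong acid is present, so the tertiary C1–O bond and the isopropenyl group are not ionised towards cyclisation on the neighbouring phenol oxygen, and the formaldehyde equivalent is washed out as a bipyridinium salt before the nucleophilic free phloroglucinol ring is released.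

Step 8
Reactants: 14 acylphloroglucinol; 15 prenyl bromide
Product: 17 3,5-dihydroxy-4-[(1R,2R,5S)-2-hydroxy-2-methyl-5-(prop-1-en-2-yl)cyclohexyl]-6,6-bis(3-methylbut-2-en-1-yl)-2-(2-methylpropanoyl)cyclohexa-2,4-dien-1-one (CNP0324849.1), via monoprenyl acylphloroglucinol 16 (not isolated)
Conditions: 15 (2.5 equiv), KOH (3.5 equiv), degassed H2O, 0 °C → rt, Ar; then aq citric acid to pH 4
Reagents that add atoms: none
Why: Alkylative dearomatisation of an acylphloroglucinol (double SN2 C-prenylation): the phenolate reacts at its only unsubstituted ring carbon to give 16, whose phenolate is alkylated again at that same carbon because the other two nucleophilic positions carry the bulky cyclohexyl group or the deactivating acyl group, water favours C- over O-alkylation, the tertiary alcohol stays un-ionised, and the new quaternary carbon bears two identical groups and is no stereocentre.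

**Compound list**
1 | geraniol, (2E)-3,7-dimethylocta-2,6-dien-1-ol | CC(C)=CCC/C(C)=C/CO | starting material
2 | [(2R,3R)-3-methyl-3-(4-methylpent-3-en-1-yl)oxiran-2-yl]methanol | CC(C)=CCC[C@@]1(C)O[C@@H]1CO | intermediate
3 | phloroglucinol (benzene-1,3,5-triol) | Oc1cc(O)cc(O)c1 | starting material
4 | 1,3,5-tris(methoxymethoxy)benzene | COCOc1cc(OCOC)cc(OCOC)c1 | intermediate
5 | [2,4,6-tris(methoxymethoxy)phenyl]lithium (formed in the flask) | [Li]c1c(OCOC)cc(OCOC)cc1OCOC | intermediate
6 | bromo[2,4,6-tris(methoxymethoxy)phenyl]magnesium (formed in the flask) | Br[Mg]c1c(OCOC)cc(OCOC)cc1OCOC | intermediate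
7 | (2S,3R)-3,7-dimethyl-2-[2,4,6-tris(methoxymethoxy)phenyl]oct-6-ene-1,3-diol | CC(C)=CCC[C@@](C)(O)[C@@H](c1c(OCOC)cc(OCOC)cc1OCOC)CO | intermediate
8 | (2R,3R)-1-iodo-3,7-dimethyl-2-[2,4,6-tris(methoxymethoxy)phenyl]oct-6-en-3-ol | CC(C)=CCC[C@@](C)(O)[C@@H](c1c(OCOC)cc(OCOC)cc1OCOC)CI | intermediate
9 | (1R,2R,4S)-1-methyl-4-(prop-1-en-2-yl)-2-[2,4,6-tris(methoxymethoxy)phenyl]cyclohexan-1-ol | C=C(C)[C@H]1CC[C@@](C)(O)[C@@H](c2c(OCOC)cc(OCOC)cc2OCOC)C1 | intermediate
10 | N-methoxy-N-methylisobutyramide | CC(C)C(=O)N(C)OC | starting material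
11 | lithium (1R,2R,4S)-2-[3-lithio-2,4,6-tris(methoxymethoxy)phenyl]-1-methyl-4-(prop-1-en-2-yl)cyclohexan-1-olate (formed in the flask) | C=C(C)[C@H]1CC[C@@](C)(O[Li])[C@@H](c2c(OCOC)cc(OCOC)c([Li])c2OCOC)C1 | intermediate
12 | 1-{3-[(1R,2R,5S)-2-hydroxy-2-methyl-5-(prop-1-en-2-yl)cyclohexyl]-2,4,6-tris(methoxymethoxy)phenyl}-2-methylpropan-1-one | C=C(C)[C@H]1CC[C@@](C)(O)[C@@H](c2c(OCOC)cc(OCOC)c(C(=O)C(C)C)c2OCOC)C1 | intermediate
13 | 2-methyl-1-{3-[(1R,2R,5S)-2-methyl-5-(prop-1-en-2-yl)-2-(trimethylsilyloxy)cyclohexyl]-2,4,6-tris(trimethylsilyloxy)phenyl}propan-1-one (formed in the flask) | C=C(C)[C@H]1CC[C@@](C)(O[Si](C)(C)C)[C@@H](c2c(O[Si](C)(C)C)cc(O[Si](C)(C)C)c(C(=O)C(C)C)c2O[Si](C)(C)C)C1 | intermediate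
14 | 1-{2,4,6-trihydroxy-3-[(1R,2R,5S)-2-hydroxy-2-methyl-5-(prop-1-en-2-yl)cyclohexyl]phenyl}-2-methylpropan-1-one | C=C(C)[C@H]1CC[C@@](C)(O)[C@@H](c2c(O)cc(O)c(C(=O)C(C)C)c2O)C1 | intermediate
15 | prenyl bromide (1-bromo-3-methylbut-2-ene) | CC(C)=CCBr | starting material
16 | 1-{2,4,6-trihydroxy-3-[(1R,2R,5S)-2-hydroxy-2-methyl-5-(prop-1-en-2-yl)cyclohexyl]-5-(3-methylbut-2-en-1-yl)phenyl}-2-methylpropan-1-one (formed in the flask) | C=C(C)[C@H]1CC[C@@](C)(O)[C@@H](c2c(O)c(CC=C(C)C)c(O)c(C(=O)C(C)C)c2O)C1 | intermediate
17 | 3,5-dihydroxy-4-[(1R,2R,5S)-2-hydroxy-2-methyl-5-(prop-1-en-2-yl)cyclohexyl]-6,6-bis(3-methylbut-2-en-1-yl)-2-(2-methylpropanoyl)cyclohexa-2,4-dien-1-one | C=C(C)[C@H]1CC[C@@](C)(O)[C@@H](C2=C(O)C(CC=C(C)C)(CC=C(C)C)C(=O)C(C(=O)C(C)C)=C2O)C1 | target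

**Step count**
Total steps: 8. Longest linear sequence: 7 (steps 1, 3, 4, 5, 6, 7, 8 from geraniol; the branch from phloroglucinol through step 2 is equally long).

**Steps most likely to fail**

1. Step 5 (key step).
- Risk: the primary radical may be consumed before ring closure, by hydrogen transfer from C2–H to cobalt, by 1,5-hydrogen shift from the allylic C5 methylene, or by 1,2-aryl migration. The chair preference may give poor facial selectivity at C4. Cobalt hydride may move the new double bond into the ring-conjugated position.
- Fallback, from 7 back to 9: the same C3–C4 bond is made by a polar pericyclic closure instead of a radical one. The primary alcohol of 7 is oxidised (Dess–Martin periodinane, NaHCO3, CH2Cl2, 0 °C) to (2R,3R)-3-hydroxy-3,7-dimethyl-2-[2,4,6-tris(methoxymethoxy)phenyl]oct-6-enal F1.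
- F1 is closed without storage by a type-I carbonyl-ene reaction of the citronellal kind (Me2AlCl, 2.2 equiv, CH2Cl2, −78 °C). This should give (1R,2S,3R,4R)-1-methyl-4-(prop-1-en-2-yl)-2-[2,4,6-tris(methoxymethoxy)phenyl]cyclohexane-1,3-diol F2. The all-equatorial chair sets C4 as before, and the concerted hydrogen transfer from a C8 methyl makes the isopropenyl group regiospecifically.
- The surplus C3 hydroxyl is removed by Barton–McCombie deoxygenation. 1,1′-Thiocarbonyldiimidazole with DMAP in toluene at 80 °C reacts only at the secondary alcohol and gives O-[(1R,2S,3R,6R)-3-hydroxy-3-methyl-6-(prop-1-en-2-yl)-2-[2,4,6-tris(methoxymethoxy)phenyl]cyclohexyl] 1H-imidazole-1-carbothioate F3. Bu3SnH with AIBN in toluene at 80 °C then gives 9.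

2. Step 3.
- Risk: transfer of the doubly ortho-substituted aryl group to C2 may be slow. Migration of the epoxide to the chain end followed by attack at C1, bromide opening at C3, or Lewis-acid rearrangement of the epoxide could then overtake C–C bond formation.
- Fallback, from 2 back to 7: C2 is activated and the free carbinol is removed. Compound 2 is oxidised (TEMPO, PhI(OAc)2, NaHCO3, MeCN/H2O, 0 °C) to (2S,3R)-3-methyl-3-(4-methylpent-3-en-1-yl)oxirane-2-carboxylic acid F4, which cannot undergo epoxide migration and whose α-carbon is the known site of cuprate attack on 2,3-epoxy acids.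
- Aryllithium 5 and CuI (0.5 equiv, Et2O/THF, −30 °C) give lithium bis[2,4,6-tris(methoxymethoxy)phenyl]cuprate F5. Used in excess (−30 → 0 °C), F5 opens F4 at C2 with inversion to (2R,3R)-3-hydroxy-3,7-dimethyl-2-[2,4,6-tris(methoxymethoxy)phenyl]oct-6-enoic acid F6. LiAlH4 (THF, 0 °C → rt) reduces F6 to 7.

3. Step 8.
- Risk: O-alkylation, a stalled second alkylation, alkylation at the ring carbon that bears the cyclohexyl group, hydrolysis of the bromide, and aerobic oxidation of the electron-rich phenolates may erode the dearomatised product.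
- Fallback, from 14 back to 17: the SN2 alkylation is replaced by palladium-catalysed allylic alkylation (Tsuji–Trost) with commercial prenyl acetate, Pd(PPh3)4 (5 mol %) and Cs2CO3 in THF at 40 °C under Ar. It is run in two stages, with 16 isolated after the first equivalent.
- O-Prenyl ethers formed kinetically are re-ionised by Pd(0), so the material is funnelled to carbon. The soft nucleophile attacks the unsubstituted terminus of the π-prenyl complex, which gives linear prenyl groups. New compounds on this way: none F0.

**Further compounds**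
F1 | step 5 | (2R,3R)-3-hydroxy-3,7-dimethyl-2-[2,4,6-tris(methoxymethoxy)phenyl]oct-6-enal | CC(C)=CCC[C@@](C)(O)[C@@H](c1c(OCOC)cc(OCOC)cc1OCOC)C=O
F2 | step 5 | (1R,2S,3R,4R)-1-methyl-4-(prop-1-en-2-yl)-2-[2,4,6-tris(methoxymethoxy)phenyl]cyclohexane-1,3-diol | C=C(C)[C@H]1CC[C@@](C)(O)[C@@H](c2c(OCOC)cc(OCOC)cc2OCOC)[C@@H]1O
F3 | step 5 | O-[(1R,2S,3R,6R)-3-hydroxy-3-methyl-6-(prop-1-en-2-yl)-2-[2,4,6-tris(methoxymethoxy)phenyl]cyclohexyl] 1H-imidazole-1-carbothioate | C=C(C)[C@H]1CC[C@@](C)(O)[C@@H](c2c(OCOC)cc(OCOC)cc2OCOC)[C@@H]1OC(=S)n1ccnc1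
F4 | step 3 | (2S,3R)-3-methyl-3-(4-methylpent-3-en-1-yl)oxirane-2-carboxylic acid | CC(C)=CCC[C@@]1(C)O[C@@H]1C(=O)O
F5 | step 3 | lithium bis[2,4,6-tris(methoxymethoxy)phenyl]cuprate | [Li+].COCOc1cc(OCOC)cc(OCOC)c1[Cu-]c1c(OCOC)cc(OCOC)cc1OCOC
F6 | step 3 | (2R,3R)-3-hydroxy-3,7-dimethyl-2-[2,4,6-tris(methoxymethoxy)phenyl]oct-6-enoic acid | CC(C)=CCC[C@@](C)(O)[C@@H](c1c(OCOC)cc(OCOC)cc1OCOC)C(=O)O
F0 | step 8 | none | none
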